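**Assumptions.** The target SMILES has 20 consecutive carbon atoms and the last one is a ring carbon. The side chain is therefore n-nonadecyl (C19) and the formula is C26H44O3. The target has no stereocentre and no stereogenic alkene, so it is achiral and "single enantiomer" needs no stereocontrol.

## Retrosynthetic overview
1. The hydroxy-p-quinone comes from Teuber (Fremy's salt) oxidation of the symmetric 2-methyl-5-nonadecylresorcinol. Its two free ring C–H positions are equivalent, so only one regioisomer can form.
2. The resorcinol comes from its bis(methyl ether) by BBr3 cleavage.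
3. The ArCH2–C18H37 unit comes from deoxygenation of a benzylic alcohol, made from ArCHO plus C18H37MgCl. The aldehyde carbon becomes C1' of the C19 chain.
4. No ring is built. The only ring is bought as 3,5-dimethoxy-4-methylbenzaldehyde and becomes the quinone in the last step.

## Route

**Step 1**
Reactants: 1, 3,5-dimethoxy-4-methylbenzaldehyde; 2, octadecylmagnesium chloride (commercial 0.5 M solution in THF)
Product: 3, (±)-1-(3,5-dimethoxy-4-methylphenyl)nonadecan-1-ol
Conditions: 2 (1.3 equiv), THF, 0 °C → rt, 2 h; then sat. aq NH4Cl
Reagents that add atoms: octadecylmagnesium chloride (2), CCCCCCCCCCCCCCCCCC[Mg]Cl, which delivers C18H37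
Why: Grignard 1,2-addition to a non-enolisable aryl aldehyde completes the C19 chain in one C–C bond formation, the aryl methyl ethers are inert, and the new carbinol centre forms racemic but is erased in Step 2.

**Step 2**
Reactants: 3, (±)-1-(3,5-dimethoxy-4-methylphenyl)nonadecan-1-ol
Product: 4, 1,3-dimethoxy-2-methyl-5-nonadecylbenzene
Conditions: H2 (4 bar), 10% Pd/C, cat. H2SO4, AcOH–EtOAc (1:1), 45 °C
Reagents that add atoms: none
Why: In this acid-assisted benzylic hydrogenolysis, direct C–O cleavage on Pd, cleavage via the acetate, and dehydration to the styrene followed by hydrogenation all give the same ArCH2 product, which removes the only stereocentre and leaves the arene and OMe groups intact at low pressure.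

**Step 3**
Reactants: 4, 1,3-dimethoxy-2-methyl-5-nonadecylbenzene
Product: 5, 2-methyl-5-nonadecylbenzene-1,3-diol
Conditions: BBr3 (3 equiv), CH2Cl2, −78 °C → rt, 12 h; then H2O
Reagents that add atoms: none (both CH3 groups leave as MeBr, and work-up supplies only H)
Why: BBr3 aryl methyl ether cleavage (O→B complexation, then SN2 attack of bromide on CH3) frees both phenols, and the saturated chain and aryl methyl have nothing that reacts.

**Step 4**
Reactants: 5, 2-methyl-5-nonadecylbenzene-1,3-diol; 6, Fremy's salt (dipotassium nitrosodisulfonate)
Product: 7, Capiquinone C, named 2-hydroxy-3-methyl-6-nonadecyl-1,4-benzoquinone or 3-hydroxy-2-methyl-5-nonadecylcyclohexa-2,5-diene-1,4-dione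
Conditions: (KSO3)2NO (3 equiv), aq KH2PO4 buffer (pH ≈ 6.5), cat. Aliquat 336, THF–H2O, rt, 3 h; then 1 M HCl to pH 2 and extract
Reagents that add atoms: Fremy's salt (6), [K+].[K+].[O]N(S(=O)(=O)[O-])S(=O)(=O)[O-], which delivers the new carbonyl O
Why: In the Teuber oxidation one equivalent forms the phenoxyl radical and a second couples through oxygen at the free C–H para to that OH and collapses to the p-quinone, and because C4 and C6 of 5 are symmetry-equivalent only 7 can form, with the other OH retained between the methyl-bearing carbon and the new carbonyl and no stereocentre created.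

**Atom balance**
- Compound 1 is C10H12O3. Adding C18H37 and H gives compound 3, C28H50O3.
- Loss of O gives compound 4, C28H50O2.
- Loss of two CH2 gives compound 5, C26H46O2.
- Gain of O and loss of 2 H gives compound 7, C26H44O3, which matches the target formula.

**Connectivity check for the last step**
- In 5 the ring carries C1-OH, C2-CH3, C3-OH, C4-H, C5-C19H39 and C6-H.
- Oxidation at C4, para to the C1 hydroxyl, gives C1=O, C2-CH3, C3-OH, C4=O, C5-C19H39 and C6-H.
- This is the connectivity written in the target SMILES.

## Compound list
1 | 3,5-dimethoxy-4-methylbenzaldehyde | COc1cc(C=O)cc(OC)c1C | starting material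
2 | octadecylmagnesium chloride | CCCCCCCCCCCCCCCCCC[Mg]Cl | starting material
3 | (±)-1-(3,5-dimethoxy-4-methylphenyl)nonadecan-1-ol (racemic) | CCCCCCCCCCCCCCCCCCC(O)c1cc(OC)c(C)c(OC)c1 | intermediate
4 | 1,3-dimethoxy-2-methyl-5-nonadecylbenzene | CCCCCCCCCCCCCCCCCCCc1cc(OC)c(C)c(OC)c1 | intermediate
5 | 2-methyl-5-nonadecylbenzene-1,3-diol | CCCCCCCCCCCCCCCCCCCc1cc(O)c(C)c(O)c1 | intermediate
6 | Fremy's salt, dipotassium nitrosodisulfonate | [K+].[K+].[O]N(S(=O)(=O)[O-])S(=O)(=O)[O-] | starting material
7 | Capiquinone C (achiral) | CCCCCCCCCCCCCCCCCCCC1=CC(=O)C(C)=C(O)C1=O | target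

## Summary
Total step count: 4
Longest linear sequence: 4

Steps most likely to fail:
1. **Step 4.**
   - Risk: the waxy substrate mixes poorly with the aqueous oxidant, and the hydroxyquinone can condense with unreacted resorcinol.
   - Fallback: install the third oxygen at the ether stage.
     - Carry out Vilsmeier–Haack formylation of 4, which has only one type of free position.
     - Convert the aldehyde to the phenol by Dakin or Baeyer–Villiger oxidation.
     - Use CAN oxidative demethylation to reach 2-methoxy-3-methyl-6-nonadecyl-1,4-benzoquinone.
     - Hydrolyse the vinylogous ester (aq NaOH/MeOH, then H+) to give 7.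
2. **Step 2.**
   - Risk: hydrogenolysis may be slow, or acid may promote Friedel–Crafts dimerisation of the electron-rich arene.
   - Fallback: drop the carbinol.
     - Carry out Wittig olefination of 1 with the ylide from octadecyltriphenylphosphonium bromide (made from 1-bromooctadecane and PPh3; NaHMDS, THF).
     - Hydrogenate the E/Z-styrene under neutral conditions (Pd/C, EtOAc) to give 4.
3. **Step 1.**
   - Risk: β-hydride reduction of the aldehyde, and C36 Wurtz hydrocarbon that is hard to separate from waxy 3.
   - Fallback: change the disconnection to an sp2–sp3 cross-coupling.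
     - Carry out Ir-catalysed C–H borylation of 2,6-dimethoxytoluene, which sterics direct to the position para to the methyl.
     - Couple with 1-bromononadecane (Suzuki–Miyaura) to give 4 directly, bypassing 3.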